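## Retrosynthetic overview

1. Target 36 comes from 34 by base equilibration of the two ketone α-methyl centres (C10, C12) plus ester hydrolysis; 34 comes from dienone 33 (CBS reduction sets C19), and 33 from cycloadduct 32 (enol ether to enone, C17=C18).
2. Cycloadduct 32 comes from linear precursor 31 by one intramolecular Diels–Alder reaction of the complete C20 chain, as in the polyketide pathway. It forms bonds C9–C14 and C8–C17, and the 14Z diene forces the cis ring fusion.
3. Precursor 31 comes from vinyl iodide 11 (C1–C7, oxirane from Sharpless epoxidation) and alkyne 27 (C8–C20) by hydrozirconation/Negishi coupling at C7–C8, then oxidation at C11.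
4. Alkyne 27 comes from aldehyde 24 and (R)-mesylate 26 (Marshall propargylation, C10–C11); 24 comes from lactone 12, enal 16 and an α-ethoxy ylide by two Wittig reactions (C14=C15, C18=C19).
5. Ring order: oxirane first (step 4), then the cyclohexanone and the cyclohexene together (step 16).

Assumption and convention: polyketide numbering (C1 = carboxyl carbon to C20; ring bonds C8–C17 and C9–C14) is used throughout; the C18=C19 enol-ether geometry is erased in step 17, so 23–32 are drawn as the 18E isomer although step 10 also gives 18Z.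

## Route

Step 1
Reactants: 1 propargyl alcohol
Product: 3 (E)-3-iodo-2-methylprop-2-en-1-ol, via alkenylalane 2 (not isolated)
Conditions: Me3Al, Cp2ZrCl2 (25 mol %), CH2Cl2, 0 °C to rt; then I2, THF, −30 to 0 °C
Reagents that add atoms: trimethylaluminium C[Al](C)C; iodine II
Why: Negishi Zr-catalysed carboalumination adds Me and Al syn across the alkyne (Me to the internal carbon) and iodinolysis of the C–Al bond goes with retention, which fixes the later 6E trisubstituted alkene.

Step 2
Reactants: 3 (E)-3-iodo-2-methylprop-2-en-1-ol; 4 ethyl 2-(triphenylphosphoranylidene)propanoate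
Product: 6 ethyl (2E,4E)-5-iodo-2,4-dimethylpenta-2,4-dienoate, via iodoenal 5 (not isolated)
Conditions: MnO2, CH2Cl2, rt
Reagents that add atoms: none
Why: Tandem allylic oxidation–Wittig olefination, in which the stabilised ylide traps the volatile enal as it forms and gives the E trisubstituted enoate.

Step 3
Reactants: 6 ethyl (2E,4E)-5-iodo-2,4-dimethylpenta-2,4-dienoate
Product: 7 (2E,4E)-5-iodo-2,4-dimethylpenta-2,4-dien-1-ol
Conditions: DIBAL-H (2.2 equiv), CH2Cl2, −78 °C
Reagents that add atoms: none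
Why: DIBAL-H 1,2-reduction of the conjugated ester gives the allylic alcohol needed for directed epoxidation and leaves the vinyl iodide and both E alkenes untouched.

Step 4
Reactants: 7 (2E,4E)-5-iodo-2,4-dimethylpenta-2,4-dien-1-ol
Product: 8 [(2S,3S)-3-[(E)-1-iodoprop-1-en-2-yl]-2-methyloxiran-2-yl]methanol
Conditions: Ti(OiPr)4 (10 mol %), L-(+)-DET (12 mol %), TBHP, 4 Å MS, CH2Cl2, −20 °C
Reagents that add atoms: tert-butyl hydroperoxide CC(C)(C)OO
Why: Sharpless asymmetric epoxidation reacts only at the allylic-alcohol alkene, and L-(+)-tartrate delivers oxygen to the face that gives the (2S,3S)-epoxy alcohol, which is C4 (S) and C5 (S) of the target.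

Step 5
Reactants: 8 [(2S,3S)-3-[(E)-1-iodoprop-1-en-2-yl]-2-methyloxiran-2-yl]methanol; 9 methyl (triphenylphosphoranylidene)acetate
Product: 11 methyl (2E)-3-[(2S,3S)-3-[(E)-1-iodoprop-1-en-2-yl]-2-methyloxiran-2-yl]prop-2-enoate, via epoxy aldehyde 10 (not isolated)
Conditions: TEMPO (cat.), PhI(OAc)2, CH2Cl2, rt; then 9, rt
Reagents that add atoms: none
Why: TEMPO/PhI(OAc)2 oxidation to the non-enolisable (α-quaternary) epoxy aldehyde, then Wittig olefination with the stabilised ylide in the same flask, gives the 2E enoate without touching the oxirane centres.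

Step 6
Reactants: 12 (R)-α-methyl-γ-butyrolactone
Product: 14 methyl (2R)-4-bromo-2-methylbutanoate, via bromo acid 13 (not isolated)
Conditions: HBr (33 % in AcOH), 70 °C; then MeOH, rt
Reagents that add atoms: hydrogen bromide Br; methanol CO
Why: Acid-mediated SN2 opening of the lactone at the O–CH2 carbon by bromide followed by Fischer esterification, with the α-stereocentre (C12) not involved.

Step 7
Reactants: 14 methyl (2R)-4-bromo-2-methylbutanoate
Product: 15 [(3R)-4-methoxy-3-methyl-4-oxobutyl]triphenylphosphonium bromide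
Conditions: PPh3, MeCN, reflux
Reagents that add atoms: triphenylphosphine c1ccc(cc1)P(c1ccccc1)c1ccccc1
Why: SN2 quaternisation of triphenylphosphine by the primary bromide gives the Wittig salt, with C12 remote from the reacting carbon.

Step 8
Reactants: 15 [(3R)-4-methoxy-3-methyl-4-oxobutyl]triphenylphosphonium bromide; 16 (2E)-4,4-dimethoxy-2-methylbut-2-enal
Product: 19 methyl (2R,4Z,6E)-2,6-dimethyl-8-oxoocta-4,6-dienoate, via phosphorus ylide 17 (not isolated), via dimethyl acetal 18 (not isolated)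
Conditions: NaHMDS, THF, −78 °C; 16, −78 °C to rt; then aq. oxalic acid, THF, 0 °C
Reagents that add atoms: water O
Why: Salt-free Wittig reaction of the non-stabilised ylide with the enal gives the 14Z alkene under kinetic control, and mild acid then hydrolyses the allylic acetal without touching the ester.

Step 9
Reactants: 20 1-chloroethyl ethyl ether (racemic)
Product: 21 (1-ethoxyethyl)triphenylphosphonium chloride (racemic)
Conditions: PPh3, toluene, rt
Reagents that add atoms: triphenylphosphine c1ccc(cc1)P(c1ccccc1)c1ccccc1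
Why: The α-chloro ether ionises readily and is captured by triphenylphosphine (SN1-type alkylation) to give the α-alkoxyalkyl Wittig salt.

Step 10
Reactants: 19 methyl (2R,4Z,6E)-2,6-dimethyl-8-oxoocta-4,6-dienoate; 21 (1-ethoxyethyl)triphenylphosphonium chloride
Product: 23 methyl (2R,4Z,6E,8E)-9-ethoxy-2,6-dimethyldeca-4,6,8-trienoate, via ethoxy ylide 22 (not isolated)
Conditions: n-BuLi, THF, −78 to −40 °C; then 19, −78 to 0 °C
Reagents that add atoms: none
Why: Wittig olefination with the non-stabilised α-ethoxy ylide attacks only the aldehyde (not the methyl ester) and installs the ethyl enol ether that is both a latent C19 ketone and a donor on the diene.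

Step 11
Reactants: 23 methyl (2R,4Z,6E,8E)-9-ethoxy-2,6-dimethyldeca-4,6,8-trienoate
Product: 24 (2R,4Z,6E,8E)-9-ethoxy-2,6-dimethyldeca-4,6,8-trienal
Conditions: DIBAL-H (1.1 equiv), CH2Cl2, −78 °C; Rochelle salt
Reagents that add atoms: none
Why: Partial DIBAL-H reduction at −78 °C stops at the tetrahedral aluminium hemiacetal, which gives the α-methyl aldehyde on work-up without epimerising C12 or hydrolysing the enol ether.

Step 12
Reactants: 25 (R)-but-3-yn-2-ol
Product: 26 (R)-but-3-yn-2-yl methanesulfonate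
Conditions: MsCl, Et3N, CH2Cl2, −78 to 0 °C
Reagents that add atoms: methanesulfonyl chloride CS(=O)(=O)Cl
Why: Mesylation forms only the O–S bond, so the propargylic carbon keeps its configuration and becomes the Marshall propargylation precursor.

Step 13
Reactants: 24 (2R,4Z,6E,8E)-9-ethoxy-2,6-dimethyldeca-4,6,8-trienal; 26 (R)-but-3-yn-2-yl methanesulfonate
Product: 27 (3S,4R,5R,7Z,9E,11E)-12-ethoxy-3,5,9-trimethyltrideca-7,9,11-trien-1-yn-4-ol
Conditions: Pd(OAc)2 (5 mol %), PPh3 (5 mol %), InI, THF/HMPA (3:1), rt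
Reagents that add atoms: none
Why: Marshall–Tamaru propargylation, in which Pd(0) opens the mesylate by anti-SN2′ to an allenylpalladium that is transmetallated to a chiral allenylindium and adds through a cyclic SE2′ transition state to give the anti adduct with net inversion at the propargylic carbon, so the (R)-mesylate sets C10 as S under reagent control (C11 is oxidised later).

Step 14
Reactants: 27 (3S,4R,5R,7Z,9E,11E)-12-ethoxy-3,5,9-trimethyltrideca-7,9,11-trien-1-yn-4-ol; 11 methyl (2E)-3-[(2S,3S)-3-[(E)-1-iodoprop-1-en-2-yl]-2-methyloxiran-2-yl]prop-2-enoate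
Product: 30 methyl (2E,4S,5S,6E,8E,10S,11R,12R,14Z,16E,18E)-19-ethoxy-4,5-epoxy-11-hydroxy-4,6,10,12,16-pentamethylicosa-2,6,8,14,16,18-hexaenoate, via alkenylzirconocene 28 (not isolated), via alkenylzinc chloride 29 (not isolated)
Conditions: Cp2Zr(H)Cl (2.2 equiv), THF, rt; ZnCl2, 0 °C; then 11, Pd(PPh3)4 (5 mol %), rt
Reagents that add atoms: none
Why: Hydrozirconation of the terminal alkyne is syn and puts Zr on C8, and Zr-to-Zn transmetallation followed by Negishi coupling with the vinyl iodide forms the C7–C8 bond at room temperature with retention of both alkene geometries (6E,8E).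

Step 15
Reactants: 30 methyl (2E,4S,5S,6E,8E,10S,11R,12R,14Z,16E,18E)-19-ethoxy-4,5-epoxy-11-hydroxy-4,6,10,12,16-pentamethylicosa-2,6,8,14,16,18-hexaenoate
Product: 31 methyl (2E,4S,5S,6E,8E,10S,12R,14Z,16E,18E)-19-ethoxy-4,5-epoxy-4,6,10,12,16-pentamethyl-11-oxoicosa-2,6,8,14,16,18-hexaenoate
Conditions: Dess–Martin periodinane, NaHCO3, CH2Cl2, 0 °C
Reagents that add atoms: none
Why: Buffered Dess–Martin oxidation of the hindered secondary alcohol gives the β,γ-unsaturated ketone under neutral conditions, so the doubly activated C10 centre is neither epimerised nor moved into conjugation.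

Step 16
Reactants: 31 methyl (2E,4S,5S,6E,8E,10S,12R,14Z,16E,18E)-19-ethoxy-4,5-epoxy-4,6,10,12,16-pentamethyl-11-oxoicosa-2,6,8,14,16,18-hexaenoate
Product: 32 methyl (2E,4S,5S,6E,8R,9R,10S,12R,14S,17R,18E)-19-ethoxy-4,5-epoxy-4,6,10,12,16-pentamethyl-11-oxo-8,17:9,14-dicycloicosa-2,6,15,18-tetraenoate (cis-fused cycloadduct)
Conditions: 12 kbar, CH2Cl2 (0.01 M), BHT (cat.), 45 °C, 72 h
Reagents that add atoms: none
Why: Intramolecular Diels–Alder reaction of the C14–C17 diene with the C8=C9 alkene, in which the 14Z diene can reach only the cis-fused transition state (tether exo, dienyl side chain endo), the syn C10/C12 methyls (deliberately epimeric to the target) sit equatorial in the chair-like tether so that only one π-face is used (the other needs a 1,3-diaxial Me/Me pair), which sets C8 (R), C9 (R) and C14 (S), while 12 kbar accelerates the cycloaddition enough to spare the heat-sensitive divinyl epoxide and outrun the [1,5]-H shift of the Z-diene.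

Step 17
Reactants: 32 cis-fused cycloadduct (ethyl enol ether)
Product: 33 methyl (2E,4S,5S,6E,8R,9R,10S,12R,14S,17E)-4,5-epoxy-4,6,10,12,16-pentamethyl-11,19-dioxo-8,17:9,14-dicycloicosa-2,6,15,17-tetraenoate
Conditions: DDQ, CH2Cl2/pH 7 phosphate buffer (10:1), 0 °C
Reagents that add atoms: water O
Why: Proposed new method: DDQ abstracts the doubly allylic C17 hydride next to the enol ether to give an ethoxy-pentadienyl (oxocarbenium) cation that water hydrolyses to the dienone, with 17E favoured because the 17Z isomer would press the acetyl group against the C16 methyl (A1,3 strain); the closest known reactions are DDQ and Saegusa–Ito dehydrogenations of silyl enol ethers and of steroidal dienol ethers to enones.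

Step 18
Reactants: 33 dienone methyl ester
Product: 34 methyl (2E,4S,5S,6E,8R,9R,10S,12R,14S,17E,19R)-4,5-epoxy-19-hydroxy-4,6,10,12,16-pentamethyl-11-oxo-8,17:9,14-dicycloicosa-2,6,15,17-tetraenoate
Conditions: (S)-2-methyl-CBS-oxazaborolidine (0.5 equiv), catecholborane, toluene, −78 °C
Reagents that add atoms: none
Why: Corey–Bakshi–Shibata reduction, in which the (S)-oxazaborolidine binds the methyl ketone with the dienyl group as the large substituent and delivers hydride 1,2 to give the 19R allylic alcohol, while the hindered α,α′-dimethyl ring ketone does not react with catecholborane at −78 °C.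

Step 19
Reactants: 34 10,12-bis-epi methyl ester
Product: 36 CNP0414188.1, (2E,4S,5S,6E,8R,9R,10R,12S,14S,17E,19R)-4,5-epoxy-19-hydroxy-4,6,10,12,16-pentamethyl-11-oxo-8,17:9,14-dicycloicosa-2,6,15,17-tetraenoic acid, via target methyl ester 35 (not isolated)
Conditions: NaOMe (0.3 equiv), MeOH, rt; then LiOH, THF/H2O, rt; 1 M HCl to pH 4
Reagents that add atoms: lithium hydroxide [Li+].[OH-]
Why: Thermodynamic epimerisation through the ketone enolates takes C10 and C12 to the only arrangement with both methyls equatorial on the cyclohexanone chair while the C8 side chain stays pseudo-axial (no A1,3 strain with the exocyclic alkene), giving 10R,12S, and hydroxide then saponifies the methyl ester.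

## Compound list

1 | propargyl alcohol (prop-2-yn-1-ol) | C#CCO | starting material
2 | (E)-3-(dimethylalumanyl)-2-methylprop-2-enyl dimethylaluminium alkoxide | C[Al](C)/C=C(\C)CO[Al](C)C | intermediate
3 | (E)-3-iodo-2-methylprop-2-en-1-ol | I/C=C(\C)CO | intermediate
4 | ethyl 2-(triphenylphosphoranylidene)propanoate | CCOC(=O)C(C)=P(c1ccccc1)(c1ccccc1)c1ccccc1 | starting material
5 | (E)-3-iodo-2-methylprop-2-enal | I/C=C(\C)C=O | intermediate
6 | ethyl (2E,4E)-5-iodo-2,4-dimethylpenta-2,4-dienoate | I/C=C(\C)/C=C(\C)C(=O)OCC | intermediate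
7 | (2E,4E)-5-iodo-2,4-dimethylpenta-2,4-dien-1-ol | I/C=C(\C)/C=C(\C)CO | intermediate
8 | [(2S,3S)-3-[(E)-1-iodoprop-1-en-2-yl]-2-methyloxiran-2-yl]methanol | I/C=C(\C)[C@@H]1O[C@@]1(C)CO | intermediate
9 | methyl (triphenylphosphoranylidene)acetate | COC(=O)C=P(c1ccccc1)(c1ccccc1)c1ccccc1 | starting material
10 | (2R,3S)-3-[(E)-1-iodoprop-1-en-2-yl]-2-methyloxirane-2-carbaldehyde | I/C=C(\C)[C@@H]1O[C@@]1(C)C=O | intermediate
11 | methyl (2E)-3-[(2S,3S)-3-[(E)-1-iodoprop-1-en-2-yl]-2-methyloxiran-2-yl]prop-2-enoate (C1–C7 fragment) | I/C=C(\C)[C@@H]1O[C@@]1(C)/C=C/C(=O)OC | intermediate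
12 | (R)-α-methyl-γ-butyrolactone, (3R)-3-methyloxolan-2-one | C[C@@H]1CCOC1=O | starting material
13 | (2R)-4-bromo-2-methylbutanoic acid | OC(=O)[C@H](C)CCBr | intermediate
14 | methyl (2R)-4-bromo-2-methylbutanoate | COC(=O)[C@H](C)CCBr | intermediate
15 | [(3R)-4-methoxy-3-methyl-4-oxobutyl]triphenylphosphonium bromide | COC(=O)[C@H](C)CC[P+](c1ccccc1)(c1ccccc1)c1ccccc1.[Br-] | intermediate
16 | (2E)-4,4-dimethoxy-2-methylbut-2-enal | COC(OC)/C=C(\C)C=O | starting material
17 | methyl (2R)-2-methyl-4-(triphenylphosphoranylidene)butanoate | COC(=O)[C@H](C)CC=P(c1ccccc1)(c1ccccc1)c1ccccc1 | intermediate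
18 | methyl (2R,4Z,6E)-8,8-dimethoxy-2,6-dimethylocta-4,6-dienoate | COC(=O)[C@H](C)C/C=C\C(C)=C\C(OC)OC | intermediate
19 | methyl (2R,4Z,6E)-2,6-dimethyl-8-oxoocta-4,6-dienoate | COC(=O)[C@H](C)C/C=C\C(C)=C\C=O | intermediate
20 | 1-chloroethyl ethyl ether (racemic) | CCOC(C)Cl | starting material
21 | (1-ethoxyethyl)triphenylphosphonium chloride (racemic) | CCOC(C)[P+](c1ccccc1)(c1ccccc1)c1ccccc1.[Cl-] | intermediate
22 | (1-ethoxyethylidene)triphenylphosphorane | CCOC(C)=P(c1ccccc1)(c1ccccc1)c1ccccc1 | intermediate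
23 | methyl (2R,4Z,6E,8E)-9-ethoxy-2,6-dimethyldeca-4,6,8-trienoate | COC(=O)[C@H](C)C/C=C\C(C)=C\C=C(/C)OCC | intermediate
24 | (2R,4Z,6E,8E)-9-ethoxy-2,6-dimethyldeca-4,6,8-trienal | O=C[C@H](C)C/C=C\C(C)=C\C=C(/C)OCC | intermediate
25 | (R)-but-3-yn-2-ol | C[C@@H](O)C#C | starting material
26 | (R)-but-3-yn-2-yl methanesulfonate | C[C@@H](OS(C)(=O)=O)C#C | intermediate
27 | (3S,4R,5R,7Z,9E,11E)-12-ethoxy-3,5,9-trimethyltrideca-7,9,11-trien-1-yn-4-ol (C8–C20 fragment) | C#C[C@H](C)[C@H](O)[C@H](C)C/C=C\C(C)=C\C=C(/C)OCC | intermediate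
28 | (E)-C8-alkenylzirconocene chloride of 27, O11 also zirconated | CCO/C(C)=C/C=C(C)/C=C\C[C@@H](C)[C@@H](O[Zr](Cl)(C1C=CC=C1)C1C=CC=C1)[C@@H](C)/C=C/[Zr](Cl)(C1C=CC=C1)C1C=CC=C1 | intermediate
29 | (E)-C8-alkenylzinc chloride of 27, O11 zirconated | CCO/C(C)=C/C=C(C)/C=C\C[C@@H](C)[C@@H](O[Zr](Cl)(C1C=CC=C1)C1C=CC=C1)[C@@H](C)/C=C/[Zn]Cl | intermediate
30 | methyl (2E,4S,5S,6E,8E,10S,11R,12R,14Z,16E,18E)-19-ethoxy-4,5-epoxy-11-hydroxy-4,6,10,12,16-pentamethylicosa-2,6,8,14,16,18-hexaenoate | CCO/C(C)=C/C=C(C)/C=C\C[C@@H](C)[C@@H](O)[C@@H](C)/C=C/C=C(\C)[C@@H]1O[C@@]1(C)/C=C/C(=O)OC | intermediate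
31 | methyl (2E,4S,5S,6E,8E,10S,12R,14Z,16E,18E)-19-ethoxy-4,5-epoxy-4,6,10,12,16-pentamethyl-11-oxoicosa-2,6,8,14,16,18-hexaenoate (Diels–Alder precursor) | CCO/C(C)=C/C=C(C)/C=C\C[C@@H](C)C(=O)[C@@H](C)/C=C/C=C(\C)[C@@H]1O[C@@]1(C)/C=C/C(=O)OC | intermediate
32 | cis-fused cycloadduct, methyl (2E,4S,5S,6E,8R,9R,10S,12R,14S,17R,18E)-19-ethoxy-4,5-epoxy-4,6,10,12,16-pentamethyl-11-oxo-8,17:9,14-dicycloicosa-2,6,15,18-tetraenoate | CC1=C[C@H]2C[C@@H](C)C(=O)[C@@H](C)[C@H]2[C@H](/C=C(\C)[C@@H]2O[C@@]2(C)/C=C/C(=O)OC)[C@@H]1/C=C(\C)OCC | intermediate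
33 | dienone, methyl (2E,4S,5S,6E,8R,9R,10S,12R,14S,17E)-4,5-epoxy-4,6,10,12,16-pentamethyl-11,19-dioxo-8,17:9,14-dicycloicosa-2,6,15,17-tetraenoate | CC1=C[C@H]2C[C@@H](C)C(=O)[C@@H](C)[C@H]2[C@H](/C=C(\C)[C@@H]2O[C@@]2(C)/C=C/C(=O)OC)/C1=C\C(C)=O | intermediate
34 | 10,12-bis-epi methyl ester, (…10S,12R,…,19R)-19-hydroxy compound | CC1=C[C@H]2C[C@@H](C)C(=O)[C@@H](C)[C@H]2[C@H](/C=C(\C)[C@@H]2O[C@@]2(C)/C=C/C(=O)OC)/C1=C\[C@@H](C)O | intermediate
35 | methyl ester of the target (10R,12S) | CC1=C[C@H]2C[C@H](C)C(=O)[C@H](C)[C@H]2[C@H](/C=C(\C)[C@@H]2O[C@@]2(C)/C=C/C(=O)OC)/C1=C\[C@@H](C)O | intermediate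
36 | CNP0414188.1, (2E,4S,5S,6E,8R,9R,10R,12S,14S,17E,19R)-4,5-epoxy-19-hydroxy-4,6,10,12,16-pentamethyl-11-oxo-8,17:9,14-dicycloicosa-2,6,15,17-tetraenoic acid | CC1=C[C@H]2C[C@H](C)C(=O)[C@H](C)[C@H]2[C@H](/C=C(\C)[C@@H]2O[C@@]2(C)/C=C/C(=O)O)/C1=C\[C@@H](C)O | target

## Step count and risks

Total step count: 19.
Longest linear sequence: 12 steps (12 to 36 through steps 6, 7, 8, 10, 11, 13, 14, 15, 16, 17, 18, 19).

Step 16 (high-pressure Diels–Alder of a Z-diene with an unactivated dienophile) is the most likely to fail: the divinyl epoxide may not survive, or the [1,5]-H shift may win. The fallback postpones the epoxide and the enoate until after the cycloaddition so that the substrate can simply be heated. It sets out from 7 and 27 and comes back at 32. Dienol 7 is silylated (TBSCl, imidazole) to tert-butyldimethylsilyl ether F1. Alkyne 27 is coupled with F1 exactly as in step 14 (through 28 and 29) to give trienyl alcohol F2, and Dess–Martin oxidation gives ketone F3. Without the epoxide, F3 is heated (toluene, BHT, 160 °C, sealed tube) to cis-fused cycloadduct F4 under the same 14Z and equatorial-methyl control. TBAF gives dienol F5, Sharpless epoxidation with L-(+)-DET gives epoxy alcohol F6, and TEMPO/PhI(OAc)2 oxidation to epoxy aldehyde F7 followed in the same flask by ylide 9 gives 32.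

Step 17 (DDQ dehydrogenation of the ethyl enol ether) is second: hydride abstraction could be slow or unselective. The fallback replaces hydride abstraction by electrophilic selenenylation and syn-elimination; it sets out from 32 and comes back at 33. PhSeCl (CH2Cl2, −78 °C, then aqueous NaHCO3) converts the enol ether into α-phenylselanyl ketone F8 (C18 epimers). H2O2/pyridine at 0 °C then gives the selenoxide, whose syn-elimination can only take the C17 hydrogen and gives dienone 33.

Step 14 (hydrozirconation/Negishi coupling next to a free alcohol, a trienyl enol ether and a vinyl epoxide) is third: zinc chloride or Pd(0) may damage the epoxide or the enol ether. The fallback separates metalation from coupling and uses copper instead of palladium and zinc for the C–C bond; it sets out from 27 and comes back at 30. Pd-catalysed hydrostannation (Bu3SnH, PdCl2(PPh3)2, THF, 0 °C) gives (E)-alkenylstannane F9, which is coupled with 11 by copper(I) thiophene-2-carboxylate in NMP at 0 °C to give 30.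

## Further compounds

F1 | step 16 | tert-butyl{[(2E,4E)-5-iodo-2,4-dimethylpenta-2,4-dien-1-yl]oxy}dimethylsilane | I/C=C(\C)/C=C(\C)CO[Si](C)(C)C(C)(C)C
F2 | step 16 | (2E,4E,6E,8S,9R,10R,12Z,14E,16E)-1-[(tert-butyldimethylsilyl)oxy]-17-ethoxy-2,4,8,10,14-pentamethyloctadeca-2,4,6,12,14,16-hexaen-9-ol | CCO/C(C)=C/C=C(C)/C=C\C[C@@H](C)[C@@H](O)[C@@H](C)/C=C/C=C(\C)/C=C(\C)CO[Si](C)(C)C(C)(C)C
F3 | step 16 | (2E,4E,6E,8S,10R,12Z,14E,16E)-1-[(tert-butyldimethylsilyl)oxy]-17-ethoxy-2,4,8,10,14-pentamethyloctadeca-2,4,6,12,14,16-hexaen-9-one | CCO/C(C)=C/C=C(C)/C=C\C[C@@H](C)C(=O)[C@@H](C)/C=C/C=C(\C)/C=C(\C)CO[Si](C)(C)C(C)(C)C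
F4 | step 16 | cis-fused cycloadduct as 32 but with a (1E,3E)-5-[(tert-butyldimethylsilyl)oxy]-2,4-dimethylpenta-1,3-dienyl group at C8 | CC1=C[C@H]2C[C@@H](C)C(=O)[C@@H](C)[C@H]2[C@H](/C=C(\C)/C=C(\C)CO[Si](C)(C)C(C)(C)C)[C@@H]1/C=C(\C)OCC
F5 | step 16 | dienol from F4, (1E,3E)-5-hydroxy-2,4-dimethylpenta-1,3-dienyl group at C8 | CC1=C[C@H]2C[C@@H](C)C(=O)[C@@H](C)[C@H]2[C@H](/C=C(\C)/C=C(\C)CO)[C@@H]1/C=C(\C)OCC
F6 | step 16 | (4S,5S)-epoxy alcohol from F5 | CC1=C[C@H]2C[C@@H](C)C(=O)[C@@H](C)[C@H]2[C@H](/C=C(\C)[C@@H]2O[C@@]2(C)CO)[C@@H]1/C=C(\C)OCC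
F7 | step 16 | epoxy aldehyde from F6 | CC1=C[C@H]2C[C@@H](C)C(=O)[C@@H](C)[C@H]2[C@H](/C=C(\C)[C@@H]2O[C@@]2(C)C=O)[C@@H]1/C=C(\C)OCC
F8 | step 17 | 18-(phenylselanyl)-19-ketone from 32 (C18 epimers) | CC1=C[C@H]2C[C@@H](C)C(=O)[C@@H](C)[C@H]2[C@H](/C=C(\C)[C@@H]2O[C@@]2(C)/C=C/C(=O)OC)[C@@H]1C([Se]c1ccccc1)C(C)=O
F9 | step 14 | (1E,3S,4R,5R,7Z,9E,11E)-12-ethoxy-3,5,9-trimethyl-1-(tributylstannyl)trideca-1,7,9,11-tetraen-4-ol | CCO/C(C)=C/C=C(C)/C=C\C[C@@H](C)[C@@H](O)[C@@H](C)/C=C/[Sn](CCCC)(CCCC)CCCC
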